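C-a = ArCH on resorcinol ring R1. C-b/C-c = C3/C2 of the trans-dihydrobenzofuran (benzo ring B1). C-d = CH on C4 of B1. C-e = ArCH on resorcinol ring R2. C-f/C-g = C3/C2 of the cis-dihydrobenzofuran (benzo ring B2). C-h = CH on C4 of B2. Ring P (eight-membered) = C-a, two carbons of R1, C-b, C3a and C4 of B1, C-d, C-h. Ring Q (eight-membered) = C-d, C-e, two carbons of R2, C-f, C3a and C4 of B2, C-h.
Cuts, in retrosynthetic order: ten O-H masked as O-Me; C-f–C-g; both aryl–C-f bonds; anisyl–C-a; C-a–C-h together with C-h–C-d; anisyl–C-e and C-d–C-e; R1–C-a; B1–C-d; C-b–C-c.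
Enabling feature: in ring P the fusion carbon C-h, which bears C4 of ring B2, lies between C-a and C-d. Removing it contracts ring P to a dibenzocycloheptenone (C-a as C=O, R1, C-b, B1, C-d). That is the only ring size the C4-acetic acid of the trans cap can form by acylating R1.
Forward order: trans furan, seven-membered ketone, arm on C-d, ring P by one-carbon insertion that also joins the halves, anisyl on C-a, ring Q, cis furan, deprotection.
Stereochemistry: C-b comes from a chiral dirhodium catalyst and C-c from acid equilibration to trans. C-e comes from convex-face conjugate addition. C-d and C-h come from base equilibration next to a ketone, and C-d is kept in the shift. C-a comes from hydride delivery anti to B2, and C-f/C-g from a cis-selective carbene insertion with the same catalyst.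
Reinforcement of the key step: R1 carries two tosyloxy groups while the ring is enlarged. This switches off the competing aryl shift and activates the carbonyl group. The methoxy group of B2 next to C-f is exchanged later for the benzylic ether that the carbene needs.

Key step: step 16

Assumption: the same enantiomer of Rh2(PTAD)4 (PTAD = N-phthaloyl-adamantylglycinate) is taken to give the (2R,3S) cis series in both steps 7 and 24.
Remark: 1, 4, 6, 13, 18 and 23 are purchased.

Step 1
Reactants: 1 1-bromo-3,5-dimethoxybenzene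
Product: 2 2-bromo-4,6-dimethoxybenzaldehyde
Conditions: POCl3, DMF, 0 → 90 °C; then H2O
Reagents that add atoms: N,N-dimethylformamide CN(C)C=O; water O
Why: Vilsmeier–Haack formylation of a 5-substituted resorcinol dimethyl ether goes to the carbon para to one methoxy group and ortho to the other, here the one next to bromine, in preference to the more crowded carbon between the two methoxy groups.

Step 2
Reactants: 2 2-bromo-4,6-dimethoxybenzaldehyde
Product: 3 2-bromo-6-hydroxy-4-methoxybenzaldehyde
Conditions: BCl3 (1.2 equiv), CH2Cl2, −78 → 0 °C; then H2O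
Reagents that add atoms: none
Why: Chelation-controlled ether cleavage, in which BCl3 bridges the aldehyde oxygen and the adjacent methoxy oxygen so that only this methyl group is lost and the para methoxy group stays.

Step 3
Reactants: 3 2-bromo-6-hydroxy-4-methoxybenzaldehyde; 4 4-methoxybenzyl chloride
Product: 5 2-bromo-4-methoxy-6-[(4-methoxybenzyl)oxy]benzaldehyde
Conditions: K2CO3, DMF, 60 °C
Reagents that add atoms: none
Why: Williamson ether synthesis on the acidic chelated phenol installs the benzylic CH2 that becomes C-c together with its anisyl ring.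

Step 4
Reactants: 6 1,3-bis(benzyloxy)-5-bromobenzene; 5 2-bromo-4-methoxy-6-[(4-methoxybenzyl)oxy]benzaldehyde
Product: 8 racemic diaryl carbinol (future C-b as CHOH between R1 and B1), via aryl Grignard reagent 7 (not isolated)
Conditions: Mg, THF, reflux; then 5, THF, 0 °C; H2O work-up
Reagents that add atoms: none
Why: Grignard addition to the aldehyde joins ring R1 to the future C-b, the aryl bromide being inert to an arylmagnesium reagent at this temperature, and the racemic carbinol centre is erased in the next step.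

Step 5
Reactants: 8 racemic diaryl carbinol
Product: 9 diaryl ketone [3,5-bis(benzyloxy)phenyl]{2-bromo-4-methoxy-6-[(4-methoxybenzyl)oxy]phenyl}methanone
Conditions: Dess–Martin periodinane, CH2Cl2, rt
Reagents that add atoms: none
Why: Dess–Martin oxidation of a secondary diaryl carbinol is mild enough for the benzyl and 4-methoxybenzyl ethers.

Step 6
Reactants: 9 diaryl ketone
Product: 10 hydrazone of 9 (E/Z mixture)
Conditions: N2H4·H2O (excess), AcOH (cat.), n-BuOH, 110 °C
Reagents that add atoms: hydrazine NN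
Why: Hydrazone condensation, driven by excess hydrazine and heat because the ketone has two ortho substituents, meets no other electrophilic group in the molecule.

Step 7
Reactants: 10 hydrazone of 9
Product: 12 (2R,3S)-3-[3,5-bis(benzyloxy)phenyl]-4-bromo-6-methoxy-2-(4-methoxyphenyl)-2,3-dihydrobenzofuran (cis), via diaryldiazomethane 11 (not isolated)
Conditions: MnO2, CH2Cl2, 0 °C, filtration; then Rh2(PTAD)4 (1 mol %; the enantiomer that gives (2R,3S)-12), CH2Cl2, 0 °C → rt
Reagents that add atoms: none
Why: Dehydrogenation of the hydrazone gives the diaryldiazomethane, and the derived donor/donor rhodium carbene undergoes 1,5 C–H insertion into the ether CH2, a reaction type known to give cis-2,3-diaryl-2,3-dihydrobenzofurans, with the chiral carboxylate ligands fixing C-b as 3S and the concerted insertion placing the anisyl group on C-c cis to R1 (2R).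

Step 8
Reactants: 12 cis 4-bromo-dihydrobenzofuran; 13 (2-tert-butoxy-2-oxoethyl)zinc chloride
Product: 14 tert-butyl 2-[(2R,3S)-3-[3,5-bis(benzyloxy)phenyl]-6-methoxy-2-(4-methoxyphenyl)-2,3-dihydrobenzofuran-4-yl]acetate (cis)
Conditions: Pd(dba)2 (5 mol %), P(t-Bu)3 (5 mol %), THF, 50 °C
Reagents that add atoms: none
Why: Negishi-type coupling of a Reformatsky reagent with an aryl bromide (neutral alpha-arylation of an ester) brings in C-d and C-a without base, so the cis ring and C-b are not touched.

Step 9
Reactants: 14 cis tert-butyl ester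
Product: 16 seven-membered cap ketone (C-a carbonyl between R1 and C-d H2; R1 as bis-benzyl ether; trans furan 2S/3S), via trans acid 15 (not isolated)
Conditions: TFA–CH2Cl2 (1:3), rt; then (CF3CO)2O, 0 °C → rt
Reagents that add atoms: none
Why: Acidolysis frees the acid, reversible ionisation of the C-c–O bond to the 4-methoxybenzyl cation lets the furan re-close to the more stable trans isomer (C-c becomes 2S, C-b unchanged), and the mixed trifluoroacetic anhydride then effects an intramolecular Friedel–Crafts acylation at the R1 carbon ortho and para to the two benzyloxy groups, the seven-membered ring being the only one the acyl carbon can reach.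

Step 10
Reactants: 16 seven-membered cap ketone; 2 2-bromo-4,6-dimethoxybenzaldehyde
Product: 17 (E)-enone (C-d=C-e; ring R2 on C-e trans to the carbonyl group)
Conditions: piperidine (cat.), AcOH (cat.), toluene, reflux, Dean–Stark trap
Reagents that add atoms: none
Why: Knoevenagel-type aldol condensation at the doubly activated (benzylic and alpha-keto) C-d H2 with a non-enolisable aldehyde, water removal driving it to the E alkene in which the bulky aryl group lies away from the carbonyl group.

Step 11
Reactants: 17 (E)-enone; 18 4-methoxyphenylmagnesium bromide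
Product: 20 arm-bearing seven-membered ketone (C-d–H trans to C-b–H across the ring; C-e R; R1 as bis-benzyl ether), via C-d epimer 19 (not isolated)
Conditions: CuBr·SMe2 (20 mol %), THF, −30 → 0 °C; H2O work-up; then DBU (cat.), toluene, rt
Reagents that add atoms: none
Why: Copper-catalysed conjugate addition of an aryl Grignard reagent, 1,2-attack being blocked by the two ortho substituents of R1, should reach C-e from the convex face of the roof-shaped tetracycle (the face of C-b–H), and DBU then equilibrates C-d so that the arm stands pseudo-axial on that same face, clear of the peri hydrogen H-5 of B1.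

Step 12
Reactants: 20 arm-bearing ketone (bis-benzyl ether)
Product: 21 arm-bearing ketone with both R1 phenols free
Conditions: BCl3, C6HMe5, CH2Cl2, −78 °C; then H2O
Reagents that add atoms: none
Why: Lewis acid debenzylation with pentamethylbenzene as a non-basic benzyl cation trap removes the two benzyl ethers at low temperature and spares the aryl methyl ethers, the aryl bromide and the trans furan.

Step 13
Reactants: 21 bis-phenol ketone
Product: 22 arm-bearing seven-membered ketone with R1 as bis-tosylate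
Conditions: TsCl, Et3N, DMAP (cat.), CH2Cl2, 0 °C → rt
Reagents that add atoms: 4-toluenesulfonyl chloride Cc1ccc(cc1)S(=O)(=O)Cl
Why: Sulfonylation of both phenols turns the two donors of R1 into acceptors, the change the ring enlargement of this ketone needs.

Step 14
Reactants: 23 2-bromo-3,5-dimethoxybenzaldehyde
Product: 24 (E)-(2-bromo-3,5-dimethoxybenzylidene)hydrazine
Conditions: N2H4·H2O (excess), EtOH, rt
Reagents that add atoms: hydrazine NN
Why: Hydrazone condensation with excess hydrazine, the excess suppressing azine formation.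

Step 15
Reactants: 24 aldehyde hydrazone
Product: 25 2-bromo-1-(diazomethyl)-3,5-dimethoxybenzene
Conditions: MnO2, Et2O–CH2Cl2, 0 °C, dark; filtered and used at once as a titrated solution
Reagents that add atoms: none
Why: Dehydrogenation of an aldehyde hydrazone with MnO2 is a standard entry to aryldiazomethanes, and the ortho bromine and the cold, acid-free solution slow its dimerisation.

Step 16
Reactants: 22 seven-membered ketone (bis-tosylate); 25 2-bromo-1-(diazomethyl)-3,5-dimethoxybenzene
Product: 28 ring P ketone (C-a carbonyl; C-h bearing the 2-bromo-3,5-dimethoxyphenyl ring B2; C-h–H anti to C-d–H), via diazonium alkoxide 26 (not isolated), via C-h epimer 27 (not isolated)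
Conditions: Sc(OTf)3 (15 mol %), 4 Å molecular sieves, toluene–CH2Cl2, −78 → −20 °C, slow addition of 25 (2.5 equiv); then DBU (cat.), rt
Reagents that add atoms: none
Why: Proposed new method: Sc(OTf)3 binds the ketone oxygen of 22, the diazo carbon of 25 adds to C-a to give diazonium alkoxide 26, and the C-a–C-d bond lying anti to the C–N2 bond shifts to C-h as N2 leaves, so that C-a–C-h and C-h–C-d form and the seven-membered ring grows to ring P. The closest known reaction type is the Lewis acid catalysed Büchner–Curtius–Schlotterbeck (Tiffeneau–Demjanov type) homologation of cycloalkanones with aryldiazomethanes to 2-arylcycloalkanones; new here is a benzo-fused aryl ketone in which a methine carbon has to shift. Ring P closes by ring expansion, a 1,2-shift inside an existing ring, so no end-to-end medium-ring cyclisation is involved. The selectivity needed is shift of C-d and not of the R1 carbon: R1 has two ortho substituents and carries tosyloxy groups ortho and para to its migrating carbon, which makes it a poor migrating group and also raises the electrophilicity of the carbonyl group, whereas C-d is a secondary benzylic carbon. C-d keeps its configuration because the shift is suprafacial, and C-h, benzylic and alpha to the ketone, is taken by DBU from the kinetic mixture containing 27 to the isomer with ring B2 trans to the arm on C-d.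

Step 17
Reactants: 28 ring P ketone; 18 4-methoxyphenylmagnesium bromide
Product: 29 tertiary carbinol at C-a (mixture at C-a; all other centres as in 28)
Conditions: LaCl3·2LiCl, THF, 0 °C → rt; H2O work-up
Reagents that add atoms: none
Why: 1,2-Addition of an aryl Grignard reagent promoted by LaCl3·2LiCl, which raises carbonyl reactivity and holds back enolisation at C-h, is helped by the electron-poor R1, and the configuration of the new carbinol carbon is irrelevant because it is ionised next.

Step 18
Reactants: 29 tertiary carbinol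
Product: 30 ring P dibromide with C-a(H)(4-methoxyphenyl) (C-a–H syn to C-h–H; R1 as bis-tosylate)
Conditions: Et3SiH, TFA, CH2Cl2, −40 → 0 °C
Reagents that add atoms: none
Why: Ionic hydrogenation, in which TFA ionises the carbinol to the 4-methoxyphenyl-stabilised cation and Et3SiH delivers hydride from the outer face that carries C-h–H, anti to ring B2, which sets C-a, while no arene can trap the cation because both ortho positions of R2 are filled and attack by C5 of B1 would require a four-atom meta bridge.

Step 19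
Reactants: 30 bis-tosylate dibromide
Product: 32 deca-O-methyl dibromide, via bis-phenol 31 (not isolated)
Conditions: KOH, MeOH–THF, 65 °C; then MeI, K2CO3, DMF, rt
Reagents that add atoms: iodomethane CI
Why: Saponification of the two aryl sulfonates at sulfur followed by Williamson methylation restores an ether protection that tolerates organolithium reagents.

Step 20
Reactants: 32 deca-O-methyl dibromide
Product: 34 ring Q ketone (C-f as C=O between R2 and B2), via dilithio compound 33 (not isolated)
Conditions: t-BuLi (4.2 equiv), THF, −78 °C; then Me2NCOCl (1.0 equiv, slow addition), −78 °C → rt; H2O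
Reagents that add atoms: dimethylcarbamoyl chloride CN(C)C(=O)Cl
Why: Double bromine–lithium exchange followed by two acyl substitutions on one carbamoyl chloride is a known way to bridge two arenes with a carbonyl group, the first aryllithium giving the dimethylamide, the second attacking it within the molecule, and the lithium hemiaminal lasting until work-up so that no further addition occurs.

Step 21
Reactants: 34 ring Q ketone
Product: 35 ring Q ketone with the B2 oxygen ortho to C-f free
Conditions: BCl3, CH2Cl2, −78 → 0 °C; then H2O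
Reagents that add atoms: none
Why: Chelation-controlled ether cleavage, the methoxy group of B2 that will become the furan oxygen being the only one ortho to a carbonyl group in the molecule.

Step 22
Reactants: 35 ortho-hydroxy ketone; 4 4-methoxybenzyl chloride
Product: 36 ring Q ketone 4-methoxybenzyl ether
Conditions: K2CO3, n-Bu4NI (cat.), DMF, 60 °C
Reagents that add atoms: none
Why: Williamson ether synthesis places next to C-f the benzylic CH2 that becomes C-g together with its anisyl ring.

Step 23
Reactants: 36 ketone 4-methoxybenzyl ether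
Product: 37 hydrazone of 36
Conditions: N2H4·H2O (large excess), AcOH (cat.), diethylene glycol, 130 °C
Reagents that add atoms: hydrazine NN
Why: Hydrazone condensation under forcing, base-free conditions, needed for a diaryl ketone with three ortho substituents, leaves the aryl and benzyl ethers untouched and cannot proceed to reduction without strong base.

Step 24
Reactants: 37 hydrazone of 36
Product: 39 deca-O-methyl ether of the target (new cis furan; C-f S and C-g R), via cyclic diaryldiazomethane 38 (not isolated)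
Conditions: MnO2, CH2Cl2, 0 °C, filtration; then Rh2(PTAD)4 (2 mol %; enantiomer as required for 39), CH2Cl2, 0 °C → rt
Reagents that add atoms: none
Why: The same donor/donor rhodium carbene 1,5 C–H insertion as in step 7 favours the oxygen- and aryl-activated ether CH2, is inherently cis selective, and with the same catalyst enantiomer should again give the 3S,2R sense, C-f–H ending on the face of ring Q that carries C-e–H and C-h–H.

Step 25
Reactants: 39 deca-O-methyl ether
Product: 40 target CNP0224452.3
Conditions: BBr3 (30 equiv), CH2Cl2, −78 → 0 °C; then ice-water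
Reagents that add atoms: none
Why: Exhaustive aryl methyl ether cleavage with BBr3, run cold and quenched cold, in which boron bound to the anisyl oxygen on C-g lowers its donor power so that the C-g–O bond of the cis furan should not ionise, while the trans furan is already the stable isomer.

Compound list
1 | 1-bromo-3,5-dimethoxybenzene | COc1cc(Br)cc(OC)c1 | starting material
2 | 2-bromo-4,6-dimethoxybenzaldehyde | COc1cc(Br)c(C=O)c(OC)c1 | intermediate
3 | 2-bromo-6-hydroxy-4-methoxybenzaldehyde | COc1cc(O)c(C=O)c(Br)c1 | intermediate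
4 | 4-methoxybenzyl chloride | COc1ccc(CCl)cc1 | starting material
5 | 2-bromo-4-methoxy-6-[(4-methoxybenzyl)oxy]benzaldehyde | COc1ccc(COc2cc(OC)cc(Br)c2C=O)cc1 | intermediate
6 | 1,3-bis(benzyloxy)-5-bromobenzene | Brc1cc(OCc2ccccc2)cc(OCc2ccccc2)c1 | starting material
7 | [3,5-bis(benzyloxy)phenyl]magnesium bromide | Br[Mg]c1cc(OCc2ccccc2)cc(OCc2ccccc2)c1 | intermediate
8 | racemic [3,5-bis(benzyloxy)phenyl]{2-bromo-4-methoxy-6-[(4-methoxybenzyl)oxy]phenyl}methanol | COc1ccc(COc2cc(OC)cc(Br)c2C(O)c2cc(OCc3ccccc3)cc(OCc3ccccc3)c2)cc1 | intermediate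
9 | [3,5-bis(benzyloxy)phenyl]{2-bromo-4-methoxy-6-[(4-methoxybenzyl)oxy]phenyl}methanone | COc1ccc(COc2cc(OC)cc(Br)c2C(=O)c2cc(OCc3ccccc3)cc(OCc3ccccc3)c2)cc1 | intermediate
10 | hydrazone of 9 (E/Z mixture) | COc1ccc(COc2cc(OC)cc(Br)c2C(=NN)c2cc(OCc3ccccc3)cc(OCc3ccccc3)c2)cc1 | intermediate
11 | diaryldiazomethane from 10 | COc1ccc(COc2cc(OC)cc(Br)c2C(=[N+]=[N-])c2cc(OCc3ccccc3)cc(OCc3ccccc3)c2)cc1 | intermediate
12 | (2R,3S)-3-[3,5-bis(benzyloxy)phenyl]-4-bromo-6-methoxy-2-(4-methoxyphenyl)-2,3-dihydrobenzofuran (cis) | c1(OCc2ccccc2)cc(OCc2ccccc2)cc(c1)[C@H]3c4c(cc(OC)cc4Br)O[C@H]3c2ccc(OC)cc2 | intermediate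
13 | (2-tert-butoxy-2-oxoethyl)zinc chloride | CC(C)(C)OC(=O)C[Zn]Cl | starting material
14 | tert-butyl 2-[(2R,3S)-3-[3,5-bis(benzyloxy)phenyl]-6-methoxy-2-(4-methoxyphenyl)-2,3-dihydrobenzofuran-4-yl]acetate (cis) | c1(OCc2ccccc2)cc(OCc2ccccc2)cc(c1)[C@H]3c4c(cc(OC)cc4CC(=O)OC(C)(C)C)O[C@H]3c2ccc(OC)cc2 | intermediate
15 | 2-[(2S,3S)-3-[3,5-bis(benzyloxy)phenyl]-6-methoxy-2-(4-methoxyphenyl)-2,3-dihydrobenzofuran-4-yl]acetic acid (trans) | c1(OCc2ccccc2)cc(OCc2ccccc2)cc(c1)[C@H]3c4c(cc(OC)cc4CC(=O)O)O[C@@H]3c2ccc(OC)cc2 | intermediate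
16 | seven-membered cap ketone: C-a carbonyl between R1 (two OBn) and C-d H2, trans furan (C-b S, C-c S) | O=C2c3c(OCc6ccccc6)cc(OCc6ccccc6)cc3[C@H]3c4c(cc(OC)cc4C2)O[C@@H]3c2ccc(OC)cc2 | intermediate
17 | (E)-enone: 16 with C-d=C-e(H)(2-bromo-4,6-dimethoxyphenyl), aryl trans to the carbonyl group | COc1cc(Br)c(c(OC)c1)/C=C2/C(=O)c3c(OCc5ccccc5)cc(OCc5ccccc5)cc3[C@H]3c4c(cc(OC)cc42)O[C@@H]3c2ccc(OC)cc2 | intermediate
18 | 4-methoxyphenylmagnesium bromide | COc1ccc([Mg]Br)cc1 | starting material
19 | C-d epimer of 20 | O=C2c3c(OCc6ccccc6)cc(OCc6ccccc6)cc3[C@H]3c4c(cc(OC)cc4[C@@H]2[C@H](c5ccc(OC)cc5)c5c(OC)cc(OC)cc5Br)O[C@@H]3c2ccc(OC)cc2 | intermediate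
20 | seven-membered ketone with arm C-e(H)(4-methoxyphenyl)(2-bromo-4,6-dimethoxyphenyl) on C-d, R1 with two OBn (C-b S, C-c S, C-d R, C-e R) | O=C2c3c(OCc6ccccc6)cc(OCc6ccccc6)cc3[C@H]3c4c(cc(OC)cc4[C@H]2[C@H](c5ccc(OC)cc5)c5c(OC)cc(OC)cc5Br)O[C@@H]3c2ccc(OC)cc2 | intermediate
21 | 20 with both R1 oxygens as free phenols | O=C2c3c(O)cc(O)cc3[C@H]3c4c(cc(OC)cc4[C@H]2[C@H](c5ccc(OC)cc5)c5c(OC)cc(OC)cc5Br)O[C@@H]3c2ccc(OC)cc2 | intermediate
22 | 21 as bis-tosylate (precursor of the key step) | O=C2c3c(OS(=O)(=O)c6ccc(C)cc6)cc(OS(=O)(=O)c6ccc(C)cc6)cc3[C@H]3c4c(cc(OC)cc4[C@H]2[C@H](c5ccc(OC)cc5)c5c(OC)cc(OC)cc5Br)O[C@@H]3c2ccc(OC)cc2 | intermediate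
23 | 2-bromo-3,5-dimethoxybenzaldehyde | COc1cc(OC)c(Br)c(C=O)c1 | starting material
24 | (E)-(2-bromo-3,5-dimethoxybenzylidene)hydrazine | COc1cc(OC)c(Br)c(/C=N/N)c1 | intermediate
25 | 2-bromo-1-(diazomethyl)-3,5-dimethoxybenzene (precursor of the key step) | COc1cc(OC)c(Br)c(C=[N+]=[N-])c1 | intermediate
26 | diazonium alkoxide from 22 and 25 (scandium on oxygen omitted; C-a and C-h undefined) | [O-]C2(C([N+]#N)c7cc(OC)cc(OC)c7Br)c3c(OS(=O)(=O)c6ccc(C)cc6)cc(OS(=O)(=O)c6ccc(C)cc6)cc3[C@H]3c4c(cc(OC)cc4[C@H]2[C@H](c5ccc(OC)cc5)c5c(OC)cc(OC)cc5Br)O[C@@H]3c2ccc(OC)cc2 | intermediate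
27 | C-h epimer of 28 | O=C2c3c(OS(=O)(=O)c6ccc(C)cc6)cc(OS(=O)(=O)c6ccc(C)cc6)cc3[C@H]3c4c(cc(OC)cc4[C@H]([C@H]2c7cc(OC)cc(OC)c7Br)[C@H](c5ccc(OC)cc5)c5c(OC)cc(OC)cc5Br)O[C@@H]3c2ccc(OC)cc2 | intermediate
28 | ring P ketone: C-a carbonyl, C-h bearing 2-bromo-3,5-dimethoxyphenyl trans to the arm on C-d, R1 as bis-tosylate (product of the key step) | O=C2c3c(OS(=O)(=O)c6ccc(C)cc6)cc(OS(=O)(=O)c6ccc(C)cc6)cc3[C@H]3c4c(cc(OC)cc4[C@H]([C@@H]2c7cc(OC)cc(OC)c7Br)[C@H](c5ccc(OC)cc5)c5c(OC)cc(OC)cc5Br)O[C@@H]3c2ccc(OC)cc2 | intermediate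
29 | tertiary carbinol: 28 with C-a(OH)(4-methoxyphenyl), mixture at C-a | OC2(c8ccc(OC)cc8)c3c(OS(=O)(=O)c6ccc(C)cc6)cc(OS(=O)(=O)c6ccc(C)cc6)cc3[C@H]3c4c(cc(OC)cc4[C@H]([C@@H]2c7cc(OC)cc(OC)c7Br)[C@H](c5ccc(OC)cc5)c5c(OC)cc(OC)cc5Br)O[C@@H]3c2ccc(OC)cc2 | intermediate
30 | ring P dibromide with C-a(H)(4-methoxyphenyl), C-a–H syn to C-h–H, R1 as bis-tosylate | COc1ccc([C@@H]2c3c(OS(=O)(=O)c6ccc(C)cc6)cc(OS(=O)(=O)c6ccc(C)cc6)cc3[C@H]3c4c(cc(OC)cc4[C@H]([C@@H]2c7cc(OC)cc(OC)c7Br)[C@H](c5ccc(OC)cc5)c5c(OC)cc(OC)cc5Br)O[C@@H]3c2ccc(OC)cc2)cc1 | intermediate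
31 | 30 with both R1 oxygens as free phenols | COc1ccc([C@@H]2c3c(O)cc(O)cc3[C@H]3c4c(cc(OC)cc4[C@H]([C@@H]2c7cc(OC)cc(OC)c7Br)[C@H](c5ccc(OC)cc5)c5c(OC)cc(OC)cc5Br)O[C@@H]3c2ccc(OC)cc2)cc1 | intermediate
32 | deca-O-methyl ring P dibromide | COc1ccc([C@@H]2c3c(OC)cc(OC)cc3[C@H]3c4c(cc(OC)cc4[C@H]([C@@H]2c7cc(OC)cc(OC)c7Br)[C@H](c5ccc(OC)cc5)c5c(OC)cc(OC)cc5Br)O[C@@H]3c2ccc(OC)cc2)cc1 | intermediate
33 | dilithio compound from 32 | COc1ccc([C@@H]2c3c(OC)cc(OC)cc3[C@H]3c4c(cc(OC)cc4[C@H]([C@@H]2c7cc(OC)cc(OC)c7[Li])[C@H](c5ccc(OC)cc5)c5c(OC)cc(OC)cc5[Li])O[C@@H]3c2ccc(OC)cc2)cc1 | intermediate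
34 | ring Q ketone: C-f as carbonyl between R2 and B2 | COc1ccc([C@@H]2c3c(OC)cc(OC)cc3[C@H]3c4c(cc(OC)cc4[C@H]4[C@H](c5ccc(OC)cc5)c5c(OC)cc(OC)cc5C(=O)c6c(OC)cc(OC)cc6[C@H]24)O[C@@H]3c2ccc(OC)cc2)cc1 | intermediate
35 | 34 with the B2 oxygen ortho to C-f as free phenol | COc1ccc([C@@H]2c3c(OC)cc(OC)cc3[C@H]3c4c(cc(OC)cc4[C@H]4[C@H](c5ccc(OC)cc5)c5c(OC)cc(OC)cc5C(=O)c6c(O)cc(OC)cc6[C@H]24)O[C@@H]3c2ccc(OC)cc2)cc1 | intermediate
36 | 35 as 4-methoxybenzyl ether | COc1ccc([C@@H]2c3c(OC)cc(OC)cc3[C@H]3c4c(cc(OC)cc4[C@H]4[C@H](c5ccc(OC)cc5)c5c(OC)cc(OC)cc5C(=O)c6c(OCc7ccc(OC)cc7)cc(OC)cc6[C@H]24)O[C@@H]3c2ccc(OC)cc2)cc1 | intermediate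
37 | hydrazone of 36 | COc1ccc([C@@H]2c3c(OC)cc(OC)cc3[C@H]3c4c(cc(OC)cc4[C@H]4[C@H](c5ccc(OC)cc5)c5c(OC)cc(OC)cc5C(=NN)c6c(OCc7ccc(OC)cc7)cc(OC)cc6[C@H]24)O[C@@H]3c2ccc(OC)cc2)cc1 | intermediate
38 | cyclic diaryldiazomethane from 37 | COc1ccc([C@@H]2c3c(OC)cc(OC)cc3[C@H]3c4c(cc(OC)cc4[C@H]4[C@H](c5ccc(OC)cc5)c5c(OC)cc(OC)cc5C(=[N+]=[N-])c6c(OCc7ccc(OC)cc7)cc(OC)cc6[C@H]24)O[C@@H]3c2ccc(OC)cc2)cc1 | intermediate
39 | deca-O-methyl ether of the target (C-a R, C-b S, C-c S, C-d R, C-e R, C-f S, C-g R, C-h S) | COc1ccc([C@@H]2c3c(OC)cc(OC)cc3[C@H]3c4c(cc(OC)cc4[C@H]4[C@H](c5ccc(OC)cc5)c5c(OC)cc(OC)cc5[C@H]5c6c(cc(OC)cc6[C@H]24)O[C@H]5c2ccc(OC)cc2)O[C@@H]3c2ccc(OC)cc2)cc1 | intermediate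
40 | CNP0224452.3 (C-a R, C-b S, C-c S, C-d R, C-e R, C-f S, C-g R, C-h S) | Oc1ccc([C@@H]2c3c(O)cc(O)cc3[C@H]3c4c(cc(O)cc4[C@H]4[C@H](c5ccc(O)cc5)c5c(O)cc(O)cc5[C@H]5c6c(cc(O)cc6[C@H]24)O[C@H]5c2ccc(O)cc2)O[C@@H]3c2ccc(O)cc2)cc1 | target

Total step count: 25.
Longest linear sequence: 23 steps (steps 1–13 and 16–25, from 1); steps 14 and 15 form the side branch.

Steps most likely to fail

Step 16. Addition of the weakly nucleophilic diazo carbon to a carbonyl group flanked by an ortho-substituted arene and a branched carbon may be slower than Lewis acid induced decay of the diazo compound. Shift of the aryl carbon may also still compete with shift of C-d.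

The fallback replaces the neutral nucleophile with a carbanion that carries its own leaving group, using only known reactions. It sets out from 25 and 22 and returns at 28.
- Diazo compound 25 reacts with p-toluenesulfinyl chloride, losing N2, to give chloro(2-bromo-3,5-dimethoxyphenyl)methyl p-tolyl sulfoxide F1.
- Deprotonation with LDA (THF, −78 °C) and addition to 22 give the beta-hydroxy alpha-chloro sulfoxide F2.
- Treatment with t-BuMgCl and then i-PrMgCl brings about sulfoxide–magnesium exchange.
- The known one-carbon ring enlargement through a magnesium beta-oxido carbenoid follows: chloride is lost, C-d shifts, and protonation of the enolate with the same DBU equilibration gives 28.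

Step 20. After the first acylation the second aryllithium may be protonated or carbamoylated before it reaches the hindered amide, so that closure of the eight-membered ring stalls.

The fallback closes the ring at the alcohol oxidation level. It sets out from 32 and returns at 34.
- The dilithio compound 33 is generated as before and treated with ethyl formate.
- The aryl aldehyde formed first is smaller and far more electrophilic than an amide, so it is captured within the molecule to give the cyclic diaryl carbinol F3.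
- Dess–Martin oxidation of F3 gives 34.

Step 24. The carbene may insert across ring Q into C-d–H. The ether CH2 may approach the wrong face of ring Q. The hydrazone formation that feeds the step may also remain incomplete at so hindered a ketone.

The fallback avoids both hydrazone and carbene. It sets out from 36 and returns at 39.
- The phosphazene base P4-t-Bu deprotonates the aryloxy-CH2-aryl group, and the carbanion adds to the neighbouring ketone to give the 3-hydroxy-2,3-dihydrobenzofuran F4.
- TsOH dehydrates F4 to the 2,3-diarylbenzofuran F5.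
- Hydrogenation (H2 under pressure, Pd/C, EtOAc–AcOH) adds both hydrogens to one face, so it can only give a cis furan, which leads to 39.

Further compounds
F1 | step 16 | chloro(2-bromo-3,5-dimethoxyphenyl)methyl p-tolyl sulfoxide (mixture of isomers) | Cc1ccc(cc1)S(=O)C(Cl)c1cc(OC)cc(OC)c1Br
F2 | step 16 | beta-hydroxy alpha-chloro sulfoxide from 22 and F1 (new centres undefined) | OC2(C(Cl)(S(=O)c8ccc(C)cc8)c7cc(OC)cc(OC)c7Br)c3c(OS(=O)(=O)c6ccc(C)cc6)cc(OS(=O)(=O)c6ccc(C)cc6)cc3[C@H]3c4c(cc(OC)cc4[C@H]2[C@H](c5ccc(OC)cc5)c5c(OC)cc(OC)cc5Br)O[C@@H]3c2ccc(OC)cc2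
F3 | step 20 | cyclic diaryl carbinol (C-f as CHOH, mixture at C-f) | COc1ccc([C@@H]2c3c(OC)cc(OC)cc3[C@H]3c4c(cc(OC)cc4[C@H]4[C@H](c5ccc(OC)cc5)c5c(OC)cc(OC)cc5C(O)c6c(OC)cc(OC)cc6[C@H]24)O[C@@H]3c2ccc(OC)cc2)cc1
F4 | step 24 | 3-hydroxy-2,3-dihydrobenzofuran (C-f as C-OH, C-f and C-g undefined) | COc1ccc([C@@H]2c3c(OC)cc(OC)cc3[C@H]3c4c(cc(OC)cc4[C@H]4[C@H](c5ccc(OC)cc5)c5c(OC)cc(OC)cc5C5(O)c6c(cc(OC)cc6[C@H]24)OC5c2ccc(OC)cc2)O[C@@H]3c2ccc(OC)cc2)cc1
F5 | step 24 | 2,3-diarylbenzofuran (C-f and C-g as the furan double bond) | COc1ccc([C@@H]2c3c(OC)cc(OC)cc3[C@H]3c4c(cc(OC)cc4[C@H]4[C@H](c5ccc(OC)cc5)c5c(OC)cc(OC)cc5-c5c6c(cc(OC)cc6[C@H]24)oc5-c2ccc(OC)cc2)O[C@@H]3c2ccc(OC)cc2)cc1
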